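Settle the reagent balance first and read the curve second. You have one flask, already followed as the west run.

- west: starting material 0.25 M; reagent 0.275 M; the very flask that is asked about, followed so far
- flask: starting material 0.25 M; reagent 0.275 M; time 2.5 h

west run (percent of the starting material charged)

| time / min | side product / % | double product / % |
|---|---|---|
| 5.00 | 16.7 | 1.7 |
| 12.0 | 26.1 | 0.5 |
| 25.0 | 28.5 | 0 |
| 60.0 | 29.0 | 0.2 |

(standard deviation of a reading: 0.3 percentage points)

- the numbers in the tables scatter by 0.3 percentage points (one standard deviation)
- the reaction counts as stopped when no species that holds the starting material changes by six tenths of a point or more over the second half of the time

* which holds at 2.5 h: what has brought the reaction to rest, or that it has not come to rest (it is still moving / forward and back rates have come level / the reagent has run out first / all of the starting material has reacted)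
* amount of side product at 2.5 h, in percent of the starting material charged

The puzzle is this: the west run holds 1.10 reagent per starting material, yet side product flattens at 28.5%, then 29.0%. That step lies within the scatter, so you reckon on about 29.0% at the asked time. Now divide the reagent charged by the side product formed at the plateau: 3.79. Call this the reagent cover. The name double product suggests two reagent per side product, and the cover stands above two. At that price the flask keeps 47.3% of its reagent, so you commit to a different ending: the unaccounted starting material has gone some unseen way, and all of it has reacted.

The forecast says the reagent has run out first and 29%, on the ground “Its disappearance points to the reagent being used up”. Your reckoning parts from it on the ending, not on the plateau.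

The flask gives all of the starting material has reacted and 29.1%, with 0% of the starting material left, which makes it the limiting reagent.

    starting material + reagent → mono adduct + released group (k = 0.0210 M⁻¹ s⁻¹)
    reagent + mono adduct → double product + released group (k = 0.0330 M⁻¹ s⁻¹)
    2 starting material → homo dimer (k = 0.0710 M⁻¹ s⁻¹)
    double product + released group → side product (k = 0.370 M⁻¹ s⁻¹)

Two reagent per side product holds: this flask's cover of 3.79 reckons 47.3% left, and 47% stands. A neighbour flask, the same but with 0.11 M of reagent, gives 15.5% side product, a cover of 2.84, still above two; that reckons 29.6% of its reagent left, and 30% stands in that flask. In this flask, homo dimer holds 70.9% of the starting material. Take that step away and side product rises from 29.1% to 41.7%, which is 18% of what is missing.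

The data were computed with constants of no real substance.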